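(Readings and results were generated by integration on assumed constants, and the scatter is random.)

- I began with the closed, stirred vessel and what its two earlier runs had put on record.

| flask | starting material | partner | time |
|---|---|---|---|
| Monday's | 0.400 M | 0.320 M |  |
| Sunday's | 0.400 M | 0.480 M |  |
| Thursday's | 0.240 M | 0.160 M | 39 min |

| run | time / min | [target] / M |
|---|---|---|
| Monday's run | 2.2 | 0.036 |
| Monday's run | 6.7 | 0.090 |
| Monday's run | 13 | 0.131 |
| Monday's run | 20 | 0.150 |
| Monday's run | 29 | 0.162 |
| Monday's run | 39 | 0.172 |
| Sunday's run | 2.2 | 0.050 |
| Sunday's run | 6.7 | 0.120 |
| Sunday's run | 13 | 0.169 |
| Sunday's run | 20 | 0.201 |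
| Sunday's run | 29 | 0.210 |
| Sunday's run | 39 | 0.225 |

(readings scatter by 0.003 M)

1. order of the initial rate in [partner], near the charge of the Monday's run, the rate being that where two percent of its starting material are target
2. target in the Thursday's run at 39 min, as a share of the starting material charged

- Overall: starting material + partner -> target.
- Constant volume, constant temperature.
- "The second partner" is partner.
- An order is taken over about fifteen percent of the charge, up and down.

- I ordered Monday's run by time scales. Its first reading gave a climb of 0.0164 M min⁻¹.
- At that climb, Monday's last reading would have needed 10.5 min, which is shorter than the 39 min of the run.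
- Monday's last interval read 1.00 × 10⁻³ M min⁻¹, which would take 172 min to make the same amount, longer than the run. So the late flask looked nearly still.
- A still flask invites dividing forward rate by return rate, so that time drops out. From Monday's last reading I kept 5.10 M⁻¹ as the closing quotient, a reaction quotient: target divided by both charges, each less that target.
- I tested it on Sunday's run. Monday's quotient gave 0.226 M of target, and Sunday's last reading was 0.225 M.
- For Thursday's run, the same quotient gave 0.0735 M, or 30.6% of the starting material charged. I held this as my estimate for 39 min, the time at which Monday's quotient was read.
- The forecast said 30%, from 27% to 32.5%, a little below my figure, and an order of 0.8, from 0.6 to 1. Its ground was: “The approach flattens well short of completion”.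

    starting material + partner ⇌ intermediate, settled at all times (1.560 M⁻¹)
    starting material + partner → target (0.2982 M⁻¹ min⁻¹)
    partner → lost reagent (0.04062 min⁻¹)
    starting material → decomposed substrate (0.03414 min⁻¹)

- Thursday's run gave 28.7% and the order came to 0.85, both inside the forecast's ranges. The steps hold no return from target, which forms with 0.298 M⁻¹ min⁻¹, so the closing quotient is a number read from the readings, not an equilibrium constant. Thursday's own quotient came to 4.42 M⁻¹, lower than Monday's. That fall from 5.10 M⁻¹ to 4.42 M⁻¹ moved Thursday's share by 1.9 percentage points.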